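**Strategy.** Everything rests on the C3–C4 bond of ring A (C1–C5, C10; drimane numbering). Ring B is (S)-carvone: its ring carbons become C5–C10, its stereocentre becomes C5 and its isopropenyl group becomes the quaternary C4 with both methyl groups. Once ring B carries the C10 methyl and cyanoethyl groups, the C6 hydroxyl and the C9 hydroxymethyl group, an iron-hydride hydrogen-atom transfer converts the isopropenyl group into the tertiary C4 radical, which adds to the nitrile carbon C3. This one operation closes ring A, creates the gem-dimethyl group and unveils the C3 ketone beside it, the feature it exploits. Mitsunobu etherification with umbelliferone and acetylation follow.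

Key step: step 7

Remark: atoms are named by drimane numbering throughout (ring A = C1, C2, C3, C4, C5, C10; ring B = C5 to C10; C11 = the CH2O carbon on C9). The ketimine formed in step 7 is hydrolysed in the same flask.

**Step 1**
Reactants: 1 (S)-(+)-carvone
Product: 2 (5S,6R)-2,6-dimethyl-5-(prop-1-en-2-yl)cyclohex-2-en-1-one (trans-6-methylcarvone)
Conditions: LiN(iPr)2, THF, −78 °C; MeI, −78 to −20 °C
Reagents that add atoms: iodomethane, CI
Why: Kinetic α′-deprotonation and enolate alkylation anti to the neighbouring isopropenyl group should give mainly the trans isomer; this centre is re-enolised in step 2, so its configuration is not critical.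

**Step 2**
Reactants: 2 (5S,6R)-2,6-dimethyl-5-(prop-1-en-2-yl)cyclohex-2-en-1-one; 3 acrylonitrile
Product: 4 3-[(1R,6R)-1,3-dimethyl-2-oxo-6-(prop-1-en-2-yl)cyclohex-3-en-1-yl]propanenitrile (ring methyl cis, cyanoethyl trans to the isopropenyl group)
Conditions: LiN(iPr)2, THF, −78 to −30 °C; t-BuOH (1.2 equiv), acrylonitrile, −78 °C; AcOH quench at −78 °C
Reagents that add atoms: none
Why: Michael addition (cyanoethylation) of the kinetic α′-enolate should occur anti to the isopropenyl group, which A(1,2) strain with the enolate methyl holds pseudoaxial, so quaternary C10 gets its methyl cis and its chain trans to the C5 substituent, while t-BuOH protonates the α-cyano carbanion before it can add back to the enone.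

**Step 3**
Reactants: 4 3-[(1R,6R)-1,3-dimethyl-2-oxo-6-(prop-1-en-2-yl)cyclohex-3-en-1-yl]propanenitrile
Product: 5 3-[(1R,6R)-2-{[tert-butyl(dimethyl)silyl]oxy}-1,3-dimethyl-6-(prop-1-en-2-yl)cyclohexa-2,4-dien-1-yl]propanenitrile
Conditions: TBSOTf, Et3N, CH2Cl2, 0 °C to rt
Reagents that add atoms: tert-butyldimethylsilyl trifluoromethanesulfonate, CC(C)(C)[Si](C)(C)OS(=O)(=O)C(F)(F)F
Why: Soft enolisation leaves the nitrile untouched, and because C10 is quaternary only the γ-hydrogens at C6 can be removed, so the linear silyl dienol ether (C9=C8, C7=C6) should form.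

**Step 4**
Reactants: 5 silyl dienol ether
Product: 7 3-[(1R,5R,6R)-5-hydroxy-1,3-dimethyl-2-oxo-6-(prop-1-en-2-yl)cyclohex-3-en-1-yl]propanenitrile, via silyloxy epoxide 6 (not isolated)
Conditions: mCPBA (1.05 equiv), NaHCO3, CH2Cl2, −40 to −10 °C; then aq. citric acid, THF, 0 °C
Reagents that add atoms: 3-chloroperbenzoic acid, OOC(=O)c1cccc(Cl)c1
Why: Vinylogous Rubottom oxidation, in which the peracid should epoxidise the terminal C6=C7 bond of the silyloxydiene (far faster than the isopropenyl group) on the face opposite to the C5 isopropenyl group and the axial C10 methyl, and the epoxide opens to the γ-hydroxy enone with the C6 hydroxyl trans to the isopropenyl group.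

**Step 5**
Reactants: 7 γ-hydroxy enone
Product: 8 3-[(3R,4R,5R,6R)-6-hydroxy-4,8-dimethyl-5-(prop-1-en-2-yl)-1-oxaspiro[2.5]oct-7-en-4-yl]propanenitrile (oxirane oxygen cis to the C10 methyl)
Conditions: Me3S+ I− and KN(SiMe3)2 (2.5 equiv each), THF, −10 to 0 °C
Reagents that add atoms: trimethylsulfonium iodide, C[S+](C)C.[I-]
Why: Corey–Chaykovsky epoxidation, in which dimethylsulfonium methylide should add 1,2 to the C9 carbonyl by axial attack anti to the axial C10 methyl, placing the oxirane oxygen on the methyl face.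

**Step 6**
Reactants: 8 alkenyl oxirane
Product: 9 3-[(1S,2R,5R,6R)-5-hydroxy-2-(hydroxymethyl)-1,3-dimethyl-6-(prop-1-en-2-yl)cyclohex-3-en-1-yl]propanenitrile
Conditions: Pd2(dba)3·CHCl3 (cat.), PBu3, HCO2H, Et3N, 1,4-dioxane, rt
Reagents that add atoms: none
Why: Palladium-catalysed formate hydrogenolysis of an alkenyl oxirane (Tsuji-type), in which zerovalent palladium ionises the allylic C9–O bond with inversion and the palladium formate delivers hydride to the more substituted terminus C9 on the metal face, so C9–H ends trans and the CH2OH group cis to the C10 methyl while the alkene stays at C7=C8.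

**Step 7**
Reactants: 9 nitrile diol
Product: 11 (4aS,5R,8R,8aS)-8-hydroxy-5-(hydroxymethyl)-1,1,4a,6-tetramethyl-3,4,4a,5,8,8a-hexahydronaphthalen-2(1H)-one, via ketimine 10 (not isolated)
Conditions: Fe(acac)3 (30 mol%), PhSiH3, EtOH/ethylene glycol, 60 °C, 0.02 M; then 1 M aq. HCl, THF, rt
Reagents that add atoms: water, O
Why: Fe(acac)3 and PhSiH3 in ethanol generate an iron hydride that transfers a hydrogen atom to the terminal CH2 of the isopropenyl group, giving the tertiary C4 radical that now carries both methyl groups; this radical adds to the nitrile carbon C3 (C3–C4 bond), and the iminyl radical is reduced by divalent iron and protonated to ketimine 10, which aqueous acid hydrolyses to the C3 ketone. The closest known reaction type is the iron-hydride HAT-initiated reductive cyclisation of alkenyl nitriles to cyclic ketones. Ring A closes in the 6-exo-dig mode through a chair-like transition state in which the C5–C4 and C10–C1 bonds are both equatorial on ring B, so the trans ring fusion follows from the existing C5 and C10 centres. No new stereocentre is formed, because C4 bears two methyl groups and C3 becomes a carbonyl. The step needs hydrogen-atom transfer to the 1,1-disubstituted alkene rather than to the trisubstituted C7=C8 alkene, which the low steric demand of the isopropenyl group and the flanking C6 and C9 substituents of the ring alkene should secure, and it needs cyclisation to outrun reduction of the radical, which the Thorpe–Ingold effect of quaternary C10 and the preorganised diequatorial arrangement favour.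

**Step 8**
Reactants: 11 keto diol; 12 umbelliferone
Product: 13 7-{[(1R,4R,4aS,8aS)-4-hydroxy-2,5,5,8a-tetramethyl-6-oxo-1,4,4a,5,6,7,8,8a-octahydronaphthalen-1-yl]methoxy}-2H-chromen-2-one
Conditions: PPh3, DIAD, THF, 0 °C to rt
Reagents that add atoms: none
Why: Mitsunobu etherification with the acidic phenol should take place only at the primary C11 hydroxyl, because the secondary allylic C6 hydroxyl is shielded by C5 and the C4 gem-dimethyl group; no stereocentre is touched.

**Step 9**
Reactants: 13 hydroxy ether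
Product: 14 (1R,4R,4aS,8aS)-3,4a,8,8-tetramethyl-7-oxo-4-{[(2-oxo-2H-chromen-7-yl)oxy]methyl}-1,4,4a,5,6,7,8,8a-octahydronaphthalen-1-yl acetate (CNP0140705.2)
Conditions: Ac2O, DMAP, pyridine, rt to 40 °C
Reagents that add atoms: acetic anhydride, CC(=O)OC(C)=O
Why: DMAP-catalysed acylation of the remaining equatorial C6 hydroxyl should proceed with retention and leaves the coumarin lactone and the C3 ketone intact.

**Compound list**

1 | (S)-(+)-carvone, (5S)-2-methyl-5-(prop-1-en-2-yl)cyclohex-2-en-1-one | CC1=CC[C@@H](CC1=O)C(C)=C | starting material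
2 | (5S,6R)-2,6-dimethyl-5-(prop-1-en-2-yl)cyclohex-2-en-1-one | C1C=C(C)C(=O)[C@H](C)[C@H]1C(C)=C | intermediate
3 | acrylonitrile | C=CC#N | starting material
4 | 3-[(1R,6R)-1,3-dimethyl-2-oxo-6-(prop-1-en-2-yl)cyclohex-3-en-1-yl]propanenitrile | C1C=C(C)C(=O)[C@](C)(CCC#N)[C@H]1C(C)=C | intermediate
5 | 3-[(1R,6R)-2-{[tert-butyl(dimethyl)silyl]oxy}-1,3-dimethyl-6-(prop-1-en-2-yl)cyclohexa-2,4-dien-1-yl]propanenitrile | C1=CC(C)=C(O[Si](C)(C)C(C)(C)C)[C@](C)(CCC#N)[C@H]1C(C)=C | intermediate
6 | C6–C7 epoxide of 5, oxygen trans to the isopropenyl group, formed and consumed in step 4 | O1[C@@H]2[C@H]1C(C)=C(O[Si](C)(C)C(C)(C)C)[C@](C)(CCC#N)[C@H]2C(C)=C | intermediate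
7 | 3-[(1R,5R,6R)-5-hydroxy-1,3-dimethyl-2-oxo-6-(prop-1-en-2-yl)cyclohex-3-en-1-yl]propanenitrile | O[C@@H]1C=C(C)C(=O)[C@](C)(CCC#N)[C@H]1C(C)=C | intermediate
8 | 3-[(3R,4R,5R,6R)-6-hydroxy-4,8-dimethyl-5-(prop-1-en-2-yl)-1-oxaspiro[2.5]oct-7-en-4-yl]propanenitrile | O[C@@H]1C=C(C)[C@@]3(OC3)[C@](C)(CCC#N)[C@H]1C(C)=C | intermediate
9 | 3-[(1S,2R,5R,6R)-5-hydroxy-2-(hydroxymethyl)-1,3-dimethyl-6-(prop-1-en-2-yl)cyclohex-3-en-1-yl]propanenitrile | O[C@@H]1C=C(C)[C@@H](CO)[C@](C)(CCC#N)[C@H]1C(C)=C | intermediate
10 | (4aS,5R,8R,8aS)-8-hydroxy-5-(hydroxymethyl)-1,1,4a,6-tetramethyl-3,4,4a,5,8,8a-hexahydronaphthalen-2(1H)-imine, formed and consumed in step 7 | O[C@@H]1C=C(C)[C@@H](CO)[C@]2(C)CCC(=N)C(C)(C)[C@@H]12 | intermediate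
11 | (4aS,5R,8R,8aS)-8-hydroxy-5-(hydroxymethyl)-1,1,4a,6-tetramethyl-3,4,4a,5,8,8a-hexahydronaphthalen-2(1H)-one | O[C@@H]1C=C(C)[C@@H](CO)[C@]2(C)CCC(=O)C(C)(C)[C@@H]12 | intermediate
12 | umbelliferone, 7-hydroxy-2H-chromen-2-one | Oc1ccc2ccc(=O)oc2c1 | starting material
13 | 7-{[(1R,4R,4aS,8aS)-4-hydroxy-2,5,5,8a-tetramethyl-6-oxo-1,4,4a,5,6,7,8,8a-octahydronaphthalen-1-yl]methoxy}-2H-chromen-2-one | O[C@@H]1C=C(C)[C@@H](COc2ccc3ccc(=O)oc3c2)[C@]2(C)CCC(=O)C(C)(C)[C@@H]12 | intermediate
14 | (1R,4R,4aS,8aS)-3,4a,8,8-tetramethyl-7-oxo-4-{[(2-oxo-2H-chromen-7-yl)oxy]methyl}-1,4,4a,5,6,7,8,8a-octahydronaphthalen-1-yl acetate | CC(=O)O[C@@H]1C=C(C)[C@@H](COc2ccc3ccc(=O)oc3c2)[C@]2(C)CCC(=O)C(C)(C)[C@@H]12 | target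

**Totals.** Total step count: 9. Longest linear sequence: 9 steps, from (S)-carvone.

**Steps most likely to fail**

Step 7 (key step). The tertiary C4 radical may be reduced by the iron hydride, giving net hydrogenation of the isopropenyl group, faster than it adds to the unactivated nitrile. The fallback sets out from 9 and comes back at 11. Cobalt-catalysed HAT hydrochlorination of the isopropenyl group (Co(BF4)2·6H2O, salen-type ligand, PhSiH3, TsCl, EtOH) should give the tertiary chloride 3-[(1S,2R,5R,6R)-6-(2-chloropropan-2-yl)-5-hydroxy-2-(hydroxymethyl)-1,3-dimethylcyclohex-3-en-1-yl]propanenitrile F1. This is cyclised in a separate radical chain ((Me3Si)3SiH, AIBN, slow addition, refluxing benzene), where the low stationary concentration of the hydrogen donor gives the radical time to add to the nitrile. The ketimine 10 is then hydrolysed with aqueous HCl to 11.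

Step 2. The α-cyano carbanion formed in the Michael addition may add back to the enone β-carbon (a second, intramolecular Michael addition that builds a bicyclo[2.2.2]octanone), and acrylonitrile may oligomerise anionically. The fallback sets out from 2 and comes back at 4. Alkylation of the same enolate with allyl bromide (LiN(iPr)2, THF, −78 °C), again anti to the isopropenyl group, should give (5R,6R)-2,6-dimethyl-6-(prop-2-en-1-yl)-5-(prop-1-en-2-yl)cyclohex-2-en-1-one F2. Nitrite-modified aldehyde-selective Wacker oxidation of the monosubstituted alkene (PdCl2(PhCN)2, CuCl2·2H2O, AgNO2, O2, t-BuOH/MeNO2) should give 3-[(1R,6R)-1,3-dimethyl-2-oxo-6-(prop-1-en-2-yl)cyclohex-3-en-1-yl]propanal F3. Hydroxylamine-O-sulfonic acid in water/THF then converts the aldehyde into nitrile 4.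

Step 6. Hydride may be delivered to C7 instead of C9 (moving the alkene to C8=C9), or the allylpalladium intermediate may lose a β-hydrogen to give a dienol. The fallback sets out from 8 and comes back at 9. A Lewis-acid Meinwald rearrangement (MgBr2·OEt2, CH2Cl2, −78 °C), with hydride shift from C11 to C9 anti to the departing oxygen, should give (1R,4R,5R,6R)-6-(2-cyanoethyl)-4-hydroxy-2,6-dimethyl-5-(prop-1-en-2-yl)cyclohex-2-ene-1-carbaldehyde F4. This is reduced at once with NaBH4 and CeCl3·7H2O (MeOH, −40 °C) to 9, before the β,γ-unsaturated aldehyde can move into conjugation.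

**Further compounds**

F1 | step 7 | 3-[(1S,2R,5R,6R)-6-(2-chloropropan-2-yl)-5-hydroxy-2-(hydroxymethyl)-1,3-dimethylcyclohex-3-en-1-yl]propanenitrile | O[C@@H]1C=C(C)[C@@H](CO)[C@](C)(CCC#N)[C@H]1C(C)(C)Cl
F2 | step 2 | (5R,6R)-2,6-dimethyl-6-(prop-2-en-1-yl)-5-(prop-1-en-2-yl)cyclohex-2-en-1-one | C1C=C(C)C(=O)[C@](C)(CC=C)[C@H]1C(C)=C
F3 | step 2 | 3-[(1R,6R)-1,3-dimethyl-2-oxo-6-(prop-1-en-2-yl)cyclohex-3-en-1-yl]propanal | C1C=C(C)C(=O)[C@](C)(CCC=O)[C@H]1C(C)=C
F4 | step 6 | (1R,4R,5R,6R)-6-(2-cyanoethyl)-4-hydroxy-2,6-dimethyl-5-(prop-1-en-2-yl)cyclohex-2-ene-1-carbaldehyde | O[C@@H]1C=C(C)[C@@H](C=O)[C@](C)(CCC#N)[C@H]1C(C)=C
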